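**Plan**

- Cuts, latest first: the aryl–C(=O) bond of the chalcone (aryllithium + cinnamic Weinreb amide); the C2–aryl bond of the oxane (arylzinc + oxocarbenium ion); the C4–aryl bond (Negishi coupling, with C3=C4 unsaturation); then C2 and C3 are excised, contracting the six-membered ring to an oxetan-2-one; last, a ketene/aldehyde [2+2] cut.
- Enabling feature: O1–C6–C5–C4 of the oxane (ring oxygen, the arylethyl-bearing carbinol carbon, CH2, the aryl-bearing carbon) is a β-oxy acyl array, i.e. the four ring atoms of a 4-substituted oxetan-2-one. Its ring strain lets an acetate enolate (future C3 and C2) break the acyl–O1 bond, and O1 then recloses on C2.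
- Forward order: aldehyde → β-lactone (four-membered ring) → two-carbon ring expansion to the oxane-2,4-dione → enol triflate → C4 arylation → hydrogenation → anomeric sulfone → C2 arylation → bromination and acylation to the chalcone → fluoride deprotection.
- Stereochemistry: C6 (S) from the catalytic asymmetric ketene–aldehyde cycloaddition; C4 (R) from hydrogenation anti to the C6 side chain (4,6-cis); C2 (R) from axial attack of the arylzinc on the oxocarbenium ion (2,6-trans, kinetic). No acid is used once C2 is set.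

Key step: step 3

Remark: oxane numbering is O1, C2 (4-hydroxyphenyl), C4 (chalcone aryl), C6 (arylethyl); the target is (2R,4R,6S). TBS = tert-butyldimethylsilyl, SEM = 2-(trimethylsilyl)ethoxymethyl.
Assumption: the quinine-derived catalyst in step 2 is taken to deliver the (S)-lactone; if the sense of induction proves opposite, the pseudoenantiomeric O-trimethylsilylquinidine is used with no other change.

**Route**

Step 1
Reactants: 1 tert-butyl(4-iodophenoxy)dimethylsilane; 2 prop-2-en-1-ol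
Product: 3 3-[4-(TBS-oxy)phenyl]propanal
Conditions: Pd(OAc)2 (3 mol %), Bu4NCl, NaHCO3, DMF, 40 °C
Reagents that add atoms: none
Why: A Heck reaction of the aryl iodide with allyl alcohol under ligand-free phase-transfer conditions should give the 3-arylpropanal directly, because β-hydride elimination toward the carbinol carbon forms an enol that tautomerizes to the aldehyde, and the aryl silyl ether tolerates the weak base.

Step 2
Reactants: 3 3-[4-(TBS-oxy)phenyl]propanal
Product: 4 (S)-4-{2-[4-(TBS-oxy)phenyl]ethyl}oxetan-2-one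
Conditions: AcCl (slow addition), i-Pr2NEt, O-trimethylsilylquinine (10 mol %), LiClO4, CH2Cl2/Et2O, −78 °C
Reagents that add atoms: acetyl chloride, CC(Cl)=O
Why: A cinchona alkaloid/lithium salt catalyzed ketene–aldehyde [2+2] cycloaddition (ketene formed in the flask, bound as an ammonium enolate, aldehyde activated by Li+) should give the 4-substituted oxetan-2-one, the alkaloid choosing the aldehyde face and so setting C6 as (S).

Step 3
Reactants: 4 (S)-4-{2-[4-(TBS-oxy)phenyl]ethyl}oxetan-2-one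
Product: 6 (S)-6-{2-[4-(TBS-oxy)phenyl]ethyl}oxane-2,4-dione, via hydroxy keto ester 5 (not isolated)
Conditions: LiN(i-Pr)2, t-BuOAc (2.5 equiv), THF, −78 °C; AcOH; then PhMe, 110 °C
Reagents that add atoms: tert-butyl acetate, CC(=O)OC(C)(C)C
Why: The lithium enolate of tert-butyl acetate should attack the strained lactone carbonyl (future C4) and the adduct should collapse with acyl–oxygen cleavage, ring strain driving a crossed Claisen condensation whose β-keto ester product is deprotonated at once and so shielded from a second addition. On heating, the tert-butyl β-keto ester loses tert-butanol to an acylketene that the freed C6 hydroxyl captures in a 6-exo-dig lactonization, so that O1, C6, C5 and C4 of the four-membered ring reappear in a six-membered ring enlarged by C3 and C2. The closest known reaction types are the acyl C–O opening of β-lactones by hard carbanions and the thermal cyclization of δ-hydroxy β-keto tert-butyl esters to oxane-2,4-diones. No new stereocenter is formed, and C6 is carried through unchanged because its C–O bond is never broken. The selectivity needed is attack at the carbonyl in preference to SN2 attack at C6 or α-deprotonation, which the hard lithium enolate at −78 °C should secure.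

Step 4
Reactants: 6 (S)-6-{2-[4-(TBS-oxy)phenyl]ethyl}oxane-2,4-dione
Product: 7 (S)-6-{2-[4-(TBS-oxy)phenyl]ethyl}-2-oxo-5,6-dihydro-2H-pyran-4-yl trifluoromethanesulfonate
Conditions: Tf2O, Et3N, CH2Cl2, −78 °C
Reagents that add atoms: trifluoromethanesulfonic anhydride, O=S(=O)(OS(=O)(=O)C(F)(F)F)C(F)(F)F
Why: The dione exists as its enol (4-hydroxy-5,6-dihydro-2H-pyran-2-one), whose O-sulfonylation at low temperature should give the vinylogous acyl triflate without touching C6.

Step 5
Reactants: 8 5-methoxybenzene-1,3-diol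
Product: 9 1-methoxy-3,5-bis(SEM-oxy)benzene
Conditions: SEMCl, i-Pr2NEt, CH2Cl2, 0 °C → rt
Reagents that add atoms: 2-(trimethylsilyl)ethoxymethyl chloride, ClCOCC[Si](C)(C)C
Why: Alkylation of both phenols gives acetal ethers that later direct metalation between them and can be removed by fluoride without acid.

Step 6
Reactants: 9 1-methoxy-3,5-bis(SEM-oxy)benzene; 7 the enol triflate
Product: 12 (S)-6-{2-[4-(TBS-oxy)phenyl]ethyl}-4-[4-methoxy-2,6-bis(SEM-oxy)phenyl]-5,6-dihydro-2H-pyran-2-one, via aryllithium 10 (not isolated), via arylzinc chloride 11 (not isolated)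
Conditions: n-BuLi, THF, 0 °C; ZnCl2, THF; then 7, Pd2(dba)3 (2 mol %), SPhos (8 mol %), THF, rt → 45 °C
Reagents that add atoms: none
Why: Directed ortho-metalation should occur at the carbon flanked by the two chelating SEM-oxy groups, and after transmetalation to zinc a Negishi coupling with the highly reactive enol triflate, using a bulky biarylphosphine suited to doubly ortho-substituted arylzincs, should form the C4–aryl bond.

Step 7
Reactants: 12 the 4-aryl-5,6-dihydro-2H-pyran-2-one
Product: 13 (4R,6S)-6-{2-[4-(TBS-oxy)phenyl]ethyl}-4-[4-methoxy-2,6-bis(SEM-oxy)phenyl]oxan-2-one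
Conditions: H2 (4 atm), Pd/C, EtOAc, rt
Reagents that add atoms: none
Why: Heterogeneous hydrogenation of the trisubstituted enoate should add hydrogen to the ring face anti to the C6 arylethyl group, as known for 6-substituted 4-alkyl- and 4-hydroxy-5,6-dihydropyran-2-ones, setting C4 as (R) with the two substituents cis and equatorial, while SEM and silyl ethers are inert.

Step 8
Reactants: 13 the cis-4,6-disubstituted oxan-2-one
Product: 15 (4R,6S)-6-{2-[4-(TBS-oxy)phenyl]ethyl}-4-[4-methoxy-2,6-bis(SEM-oxy)phenyl]-2-(phenylsulfonyl)oxane (anomer mixture), via lactol 14 (not isolated)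
Conditions: i-Bu2AlH, CH2Cl2, −78 °C; aq KNaC4H4O6; then PhSO2H, CaCl2, CH2Cl2, rt
Reagents that add atoms: benzenesulfinic acid, O=S(O)c1ccccc1
Why: Partial reduction of the δ-lactone at −78 °C should stop at the lactol, which condenses with the sulfinic acid through the oxocarbenium ion to the anomeric sulfone, a stable oxocarbenium precursor whose anomeric configuration is irrelevant.

Step 9
Reactants: 15 the anomeric sulfone; 16 (4-bromophenoxy)(tert-butyl)dimethylsilane
Product: 19 (2R,4R,6S)-2-[4-(TBS-oxy)phenyl]-6-{2-[4-(TBS-oxy)phenyl]ethyl}-4-[4-methoxy-2,6-bis(SEM-oxy)phenyl]oxane, via Grignard reagent 17 (not isolated), via arylzinc bromide 18 (not isolated)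
Conditions: Mg, THF; ZnBr2, THF; then 15, THF, rt
Reagents that add atoms: none
Why: ZnBr2 should ionize the sulfone to the oxocarbenium ion, which in the half-chair with the C4 and C6 groups pseudo-equatorial is attacked by the arylzinc along the axial trajectory, so the new aryl group becomes axial at C2 (R) and trans to both substituents, as known for arylzinc additions to 6-substituted 2-sulfonyl oxanes; the weak zinc Lewis acid in THF should not re-ionize the benzylic ether, so the kinetic isomer is kept.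

Step 10
Reactants: 19 the 2,4,6-trisubstituted oxane
Product: 20 (2R,4R,6S)-4-[3-bromo-4-methoxy-2,6-bis(SEM-oxy)phenyl]-2-[4-(TBS-oxy)phenyl]-6-{2-[4-(TBS-oxy)phenyl]ethyl}oxane
Conditions: NBS (1.0 equiv), NaHCO3, CH2Cl2, −78 → −20 °C, dark
Reagents that add atoms: N-bromosuccinimide, O=C1CCC(=O)N1Br
Why: Electrophilic aromatic bromination should occur only on the far more electron-rich trialkoxy ring, whose two free positions are equivalent by rotation about the C4–aryl bond, giving one monobromide under neutral conditions.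

Step 11
Reactants: 21 4-(TBS-oxy)benzaldehyde; 22 diethyl {2-[methoxy(methyl)amino]-2-oxoethyl}phosphonate
Product: 23 (E)-3-[4-(TBS-oxy)phenyl]-N-methoxy-N-methylprop-2-enamide
Conditions: LiCl, i-Pr2NEt, MeCN, rt
Reagents that add atoms: none
Why: A Horner–Wadsworth–Emmons olefination under mild lithium chloride/amine conditions should give the (E)-cinnamic Weinreb amide without loss of the aryl silyl ether.

Step 12
Reactants: 20 the aryl bromide; 23 the cinnamic Weinreb amide
Product: 25 (E)-1-{3-[(2R,4R,6S)-2-[4-(TBS-oxy)phenyl]-6-{2-[4-(TBS-oxy)phenyl]ethyl}oxan-4-yl]-6-methoxy-2,4-bis(SEM-oxy)phenyl}-3-[4-(TBS-oxy)phenyl]prop-2-en-1-one, via aryllithium 24 (not isolated)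
Conditions: t-BuLi (2 equiv), THF, −78 °C; then 23, −78 → 0 °C; AcOH
Reagents that add atoms: none
Why: Bromine–lithium exchange at −78 °C should outpace any deprotonation, and the aryllithium should add 1,2 to the Weinreb amide to a chelated tetrahedral intermediate that releases the (E)-enone only on quench, forming the chalcone ketone without acid and without over-addition.

Step 13
Reactants: 25 the fully protected chalcone
Product: 26 (E)-1-{2,4-dihydroxy-3-[(2R,4R,6S)-2-(4-hydroxyphenyl)-6-[2-(4-hydroxyphenyl)ethyl]oxan-4-yl]-6-methoxyphenyl}-3-(4-hydroxyphenyl)prop-2-en-1-one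
Conditions: Bu4NF (excess), THF/DMPU, 0 → 45 °C, argon sweep; AcOH
Reagents that add atoms: none
Why: Fluoride should cleave the three aryl silyl ethers directly and the two SEM ethers by attack at the remote silicon with loss of ethene and formaldehyde (the departing phenoxides being activated by the ortho/para carbonyl), so all five groups come off without acid, which would epimerize the axial benzylic C2–O bond, and without reducing the enone.

**Compound list**

1 | tert-butyl(4-iodophenoxy)dimethylsilane | CC(C)(C)[Si](C)(C)Oc1ccc(I)cc1 | starting material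
2 | prop-2-en-1-ol | C=CCO | starting material
3 | 3-[4-(TBS-oxy)phenyl]propanal | O=CCCc1ccc(O[Si](C)(C)C(C)(C)C)cc1 | intermediate
4 | (S)-4-{2-[4-(TBS-oxy)phenyl]ethyl}oxetan-2-one | O=C1C[C@H](CCc2ccc(O[Si](C)(C)C(C)(C)C)cc2)O1 | intermediate
5 | tert-butyl (S)-7-[4-(TBS-oxy)phenyl]-5-hydroxy-3-oxoheptanoate (not isolated) | CC(C)(C)OC(=O)CC(=O)C[C@@H](O)CCc1ccc(O[Si](C)(C)C(C)(C)C)cc1 | intermediate
6 | (S)-6-{2-[4-(TBS-oxy)phenyl]ethyl}oxane-2,4-dione | O=C1CC(=O)C[C@H](CCc2ccc(O[Si](C)(C)C(C)(C)C)cc2)O1 | intermediate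
7 | (S)-6-{2-[4-(TBS-oxy)phenyl]ethyl}-2-oxo-5,6-dihydro-2H-pyran-4-yl trifluoromethanesulfonate | O=C1C=C(OS(=O)(=O)C(F)(F)F)C[C@H](CCc2ccc(O[Si](C)(C)C(C)(C)C)cc2)O1 | intermediate
8 | 5-methoxybenzene-1,3-diol | COc1cc(O)cc(O)c1 | starting material
9 | 1-methoxy-3,5-bis{[2-(trimethylsilyl)ethoxy]methoxy}benzene | COc1cc(OCOCC[Si](C)(C)C)cc(OCOCC[Si](C)(C)C)c1 | intermediate
10 | [4-methoxy-2,6-bis(SEM-oxy)phenyl]lithium (not isolated) | COc1cc(OCOCC[Si](C)(C)C)c([Li])c(OCOCC[Si](C)(C)C)c1 | intermediate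
11 | chloro[4-methoxy-2,6-bis(SEM-oxy)phenyl]zinc (not isolated) | COc1cc(OCOCC[Si](C)(C)C)c([Zn]Cl)c(OCOCC[Si](C)(C)C)c1 | intermediate
12 | (S)-6-{2-[4-(TBS-oxy)phenyl]ethyl}-4-[4-methoxy-2,6-bis(SEM-oxy)phenyl]-5,6-dihydro-2H-pyran-2-one | COc1cc(OCOCC[Si](C)(C)C)c(C2=CC(=O)O[C@@H](CCc3ccc(O[Si](C)(C)C(C)(C)C)cc3)C2)c(OCOCC[Si](C)(C)C)c1 | intermediate
13 | (4R,6S)-6-{2-[4-(TBS-oxy)phenyl]ethyl}-4-[4-methoxy-2,6-bis(SEM-oxy)phenyl]oxan-2-one | COc1cc(OCOCC[Si](C)(C)C)c([C@@H]2C[C@H](CCc3ccc(O[Si](C)(C)C(C)(C)C)cc3)OC(=O)C2)c(OCOCC[Si](C)(C)C)c1 | intermediate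
14 | (4R,6S)-6-{2-[4-(TBS-oxy)phenyl]ethyl}-4-[4-methoxy-2,6-bis(SEM-oxy)phenyl]oxan-2-ol, anomer mixture (not isolated) | COc1cc(OCOCC[Si](C)(C)C)c([C@@H]2C[C@H](CCc3ccc(O[Si](C)(C)C(C)(C)C)cc3)OC(O)C2)c(OCOCC[Si](C)(C)C)c1 | intermediate
15 | (4R,6S)-6-{2-[4-(TBS-oxy)phenyl]ethyl}-4-[4-methoxy-2,6-bis(SEM-oxy)phenyl]-2-(phenylsulfonyl)oxane, anomer mixture | COc1cc(OCOCC[Si](C)(C)C)c([C@@H]2C[C@H](CCc3ccc(O[Si](C)(C)C(C)(C)C)cc3)OC(S(=O)(=O)c3ccccc3)C2)c(OCOCC[Si](C)(C)C)c1 | intermediate
16 | (4-bromophenoxy)(tert-butyl)dimethylsilane | CC(C)(C)[Si](C)(C)Oc1ccc(Br)cc1 | starting material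
17 | [4-(TBS-oxy)phenyl]magnesium bromide (not isolated) | Br[Mg]c1ccc(O[Si](C)(C)C(C)(C)C)cc1 | intermediate
18 | bromo[4-(TBS-oxy)phenyl]zinc (not isolated) | Br[Zn]c1ccc(O[Si](C)(C)C(C)(C)C)cc1 | intermediate
19 | (2R,4R,6S)-2-[4-(TBS-oxy)phenyl]-6-{2-[4-(TBS-oxy)phenyl]ethyl}-4-[4-methoxy-2,6-bis(SEM-oxy)phenyl]oxane | COc1cc(OCOCC[Si](C)(C)C)c([C@@H]2C[C@H](CCc3ccc(O[Si](C)(C)C(C)(C)C)cc3)O[C@@H](c3ccc(O[Si](C)(C)C(C)(C)C)cc3)C2)c(OCOCC[Si](C)(C)C)c1 | intermediate
20 | (2R,4R,6S)-4-[3-bromo-4-methoxy-2,6-bis(SEM-oxy)phenyl]-2-[4-(TBS-oxy)phenyl]-6-{2-[4-(TBS-oxy)phenyl]ethyl}oxane | COc1cc(OCOCC[Si](C)(C)C)c([C@@H]2C[C@H](CCc3ccc(O[Si](C)(C)C(C)(C)C)cc3)O[C@@H](c3ccc(O[Si](C)(C)C(C)(C)C)cc3)C2)c(OCOCC[Si](C)(C)C)c1Br | intermediate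
21 | 4-(TBS-oxy)benzaldehyde | CC(C)(C)[Si](C)(C)Oc1ccc(C=O)cc1 | starting material
22 | diethyl {2-[methoxy(methyl)amino]-2-oxoethyl}phosphonate | CCOP(=O)(CC(=O)N(C)OC)OCC | starting material
23 | (E)-3-[4-(TBS-oxy)phenyl]-N-methoxy-N-methylprop-2-enamide | CON(C)C(=O)/C=C/c1ccc(O[Si](C)(C)C(C)(C)C)cc1 | intermediate
24 | aryllithium from 20, lithium in place of bromine (not isolated) | COc1cc(OCOCC[Si](C)(C)C)c([C@@H]2C[C@H](CCc3ccc(O[Si](C)(C)C(C)(C)C)cc3)O[C@@H](c3ccc(O[Si](C)(C)C(C)(C)C)cc3)C2)c(OCOCC[Si](C)(C)C)c1[Li] | intermediate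
25 | (E)-1-{3-[(2R,4R,6S)-2-[4-(TBS-oxy)phenyl]-6-{2-[4-(TBS-oxy)phenyl]ethyl}oxan-4-yl]-6-methoxy-2,4-bis(SEM-oxy)phenyl}-3-[4-(TBS-oxy)phenyl]prop-2-en-1-one | COc1cc(OCOCC[Si](C)(C)C)c([C@@H]2C[C@H](CCc3ccc(O[Si](C)(C)C(C)(C)C)cc3)O[C@@H](c3ccc(O[Si](C)(C)C(C)(C)C)cc3)C2)c(OCOCC[Si](C)(C)C)c1C(=O)/C=C/c1ccc(O[Si](C)(C)C(C)(C)C)cc1 | intermediate
26 | (E)-1-{2,4-dihydroxy-3-[(2R,4R,6S)-2-(4-hydroxyphenyl)-6-[2-(4-hydroxyphenyl)ethyl]oxan-4-yl]-6-methoxyphenyl}-3-(4-hydroxyphenyl)prop-2-en-1-one | COc1cc(O)c([C@@H]2C[C@H](CCc3ccc(O)cc3)O[C@@H](c3ccc(O)cc3)C2)c(O)c1C(=O)/C=C/c1ccc(O)cc1 | target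

**Step count and risks**

Total steps: 13. Longest linear sequence: 11 (steps 1, 2, 3, 4, 6, 7, 8, 9, 10, 12, 13).

Most likely to fail:

Step 9. The arylzinc may capture the hindered oxocarbenium ion slowly or with poor axial/equatorial facial selectivity, elimination to the cyclic enol ether may compete, and the kinetic product may equilibrate toward the all-equatorial epimer. The fallback reverses polarity at C2 and sets out from sulfone 15. Reductive lithiation with LiC10H8 in THF at −78 °C should give the configurationally stable axial organolithium [(2S,4S,6S)-6-{2-[4-(TBS-oxy)phenyl]ethyl}-4-[4-methoxy-2,6-bis(SEM-oxy)phenyl]oxan-2-yl]lithium F1, which is trapped with Bu3SnCl with retention to the axial stannane tributyl[(2S,4R,6S)-6-{2-[4-(TBS-oxy)phenyl]ethyl}-4-[4-methoxy-2,6-bis(SEM-oxy)phenyl]oxan-2-yl]stannane F2. A stereoretentive Stille arylation of F2 with aryl iodide 1 (Pd2(dba)3, a bulky electron-poor biarylphosphine, CuCl, KF, 1,4-dioxane, heat) comes back to the route at 19.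

Step 13. Cleavage of the SEM ethers may stall, liberated formaldehyde may hydroxymethylate the free position of the electron-rich chalcone ring, and the basic medium may cyclize the 2'-hydroxychalcone to the flavanone. The fallback separates the two kinds of protecting group and sets out from 25. Buffered Bu4NF/AcOH in THF at 0 °C should remove only the silyl ethers, giving (E)-1-{3-[(2R,4R,6S)-2-(4-hydroxyphenyl)-6-[2-(4-hydroxyphenyl)ethyl]oxan-4-yl]-6-methoxy-2,4-bis(SEM-oxy)phenyl}-3-(4-hydroxyphenyl)prop-2-en-1-one F3. The two SEM acetals are then cleaved by bidentate chelation and bromide attack with MgBr2·OEt2 in Et2O/MeNO2 at room temperature, which releases no free formaldehyde and arrives at 26.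

Step 6. Lithiation may occur in part at the position between one SEM-oxy group and the methoxy group, and slow transmetalation of the doubly ortho-substituted arylzinc may let the vinylogous acyl triflate decompose. The fallback sets out from aryllithium 10, which is quenched with 2-isopropoxy-4,4,5,5-tetramethyl-1,3,2-dioxaborolane to the isolable 2-[4-methoxy-2,6-bis(SEM-oxy)phenyl]-4,4,5,5-tetramethyl-1,3,2-dioxaborolane F4, from which any regioisomer is removed. A Suzuki–Miyaura coupling of F4 with triflate 7 (Pd(OAc)2, SPhos, K3PO4, PhMe/H2O, 40 °C) comes back to the route at 12.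

**Further compounds**

F1 | step 9 | [(2S,4S,6S)-6-{2-[4-(TBS-oxy)phenyl]ethyl}-4-[4-methoxy-2,6-bis(SEM-oxy)phenyl]oxan-2-yl]lithium, axial, not isolated | COc1cc(OCOCC[Si](C)(C)C)c([C@@H]2C[C@H](CCc3ccc(O[Si](C)(C)C(C)(C)C)cc3)O[C@@H]([Li])C2)c(OCOCC[Si](C)(C)C)c1
F2 | step 9 | tributyl[(2S,4R,6S)-6-{2-[4-(TBS-oxy)phenyl]ethyl}-4-[4-methoxy-2,6-bis(SEM-oxy)phenyl]oxan-2-yl]stannane | COc1cc(OCOCC[Si](C)(C)C)c([C@@H]2C[C@H](CCc3ccc(O[Si](C)(C)C(C)(C)C)cc3)O[C@@H]([Sn](CCCC)(CCCC)CCCC)C2)c(OCOCC[Si](C)(C)C)c1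
F3 | step 13 | (E)-1-{3-[(2R,4R,6S)-2-(4-hydroxyphenyl)-6-[2-(4-hydroxyphenyl)ethyl]oxan-4-yl]-6-methoxy-2,4-bis(SEM-oxy)phenyl}-3-(4-hydroxyphenyl)prop-2-en-1-one | COc1cc(OCOCC[Si](C)(C)C)c([C@@H]2C[C@H](CCc3ccc(O)cc3)O[C@@H](c3ccc(O)cc3)C2)c(OCOCC[Si](C)(C)C)c1C(=O)/C=C/c1ccc(O)cc1
F4 | step 6 | 2-[4-methoxy-2,6-bis(SEM-oxy)phenyl]-4,4,5,5-tetramethyl-1,3,2-dioxaborolane | COc1cc(OCOCC[Si](C)(C)C)c(B2OC(C)(C)C(C)(C)O2)c(OCOCC[Si](C)(C)C)c1
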